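The target is disconnected at the four aryl C–O bonds lying ortho to its two ketones: on ring A (pentanoyl ring) the hydroxyls at C2 and C6 flank the acyl carbon C1, and on ring B (butanoyl, methoxy ring, numbered from the bridge carbon C1′) the hydroxyls at C2′ and C4′ flank C3′. A single palladium-catalysed, carbonyl-directed oxidation installs all four oxygens on a bis(acylaryl)methane whose only aromatic C–H bonds are these four. The precursor carries the remaining para oxygens as an acetate (ring A) and a methyl ether (ring B) and is assembled from two para-acylated ortho-cresol units joined through a chloromethylation and Friedel–Crafts benzylation sequence.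

Key step: step 6

Remark: the target has no stereocentre, so nothing has to be set or preserved; 2-methylanisole is taken as the purchased O-methyl form of ortho-cresol for ring B.

Step 1
Reactants: 1 2-methylphenol; 2 pentanoyl chloride
Product: 4 1-(4-hydroxy-3-methylphenyl)pentan-1-one, via 2-methylphenyl pentanoate 3 (not isolated)
Conditions: TfOH (neat), 0 °C → rt
Reagents that add atoms: none
Why: In neat triflic acid the phenol is O-acylated and the aryl ester undergoes Fries rearrangement (Friedel–Crafts acylation) to the open position para to the hydroxyl, which the low temperature favours over the single free ortho site.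

Step 2
Reactants: 5 2-methylanisole (1-methoxy-2-methylbenzene); 6 butanoyl chloride
Product: 7 1-(4-methoxy-3-methylphenyl)butan-1-one
Conditions: AlCl3, CH2Cl2, 0 °C → rt
Reagents that add atoms: none
Why: Friedel–Crafts acylation should occur para to the methoxy group, the strongest director, and stop after one acylation because the ketone formed deactivates the ring.

Step 3
Reactants: 7 1-(4-methoxy-3-methylphenyl)butan-1-one; 8 formaldehyde (as paraformaldehyde)
Product: 9 1-[3-(chloromethyl)-4-methoxy-5-methylphenyl]butan-1-one
Conditions: (CH2O)n, conc. HCl, ZnCl2 (cat.), 50 °C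
Reagents that add atoms: hydrogen chloride, Cl
Why: Blanc chloromethylation should attack C5, the only position that is both ortho to the methoxy donor and meta to the acyl group, and the deactivated ring should resist further alkylation by the benzyl chloride, as 4-acylanisoles are known to behave.

Step 4
Reactants: 9 1-[3-(chloromethyl)-4-methoxy-5-methylphenyl]butan-1-one; 4 1-(4-hydroxy-3-methylphenyl)pentan-1-one
Product: 10 1-[3-[(5-butanoyl-2-methoxy-3-methylphenyl)methyl]-4-hydroxy-5-methylphenyl]pentan-1-one
Conditions: ZnCl2 (0.3 equiv), 4 (2.5 equiv), 1,2-dichloroethane, 70 °C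
Reagents that add atoms: none
Why: In this Friedel–Crafts benzylation the 2-methoxybenzyl cation from 9 should attack the excess phenol 4 at its single free position ortho to the hydroxyl (meta to the acyl group), while ring B of 9 has no activated position left for self-alkylation.

Step 5
Reactants: 10 1-[3-[(5-butanoyl-2-methoxy-3-methylphenyl)methyl]-4-hydroxy-5-methylphenyl]pentan-1-one
Product: 11 2-[(5-butanoyl-2-methoxy-3-methylphenyl)methyl]-6-methyl-4-pentanoylphenyl acetate
Conditions: Ac2O, pyridine, DMAP (cat.), CH2Cl2, rt
Reagents that add atoms: acetic anhydride, CC(=O)OC(C)=O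
Why: DMAP-catalysed O-acylation of the hindered phenol should give the aryl acetate, which masks the para oxygen of ring A as an electron-poor, non-chelating ester for the oxidation.

Step 6
Reactants: 11 2-[(5-butanoyl-2-methoxy-3-methylphenyl)methyl]-6-methyl-4-pentanoylphenyl acetate
Product: 13 2-[(3-butanoyl-2,4-dihydroxy-6-methoxy-5-methylphenyl)methyl]-3,5-dihydroxy-6-methyl-4-pentanoylphenyl acetate, via tetrakis(trifluoroacetate) ester 12 (not isolated)
Conditions: Pd(OAc)2 (20 mol %), K2S2O8 (6 equiv), TFA/TFAA (3:1), 50 °C; then H2O, THF, rt
Reagents that add atoms: trifluoroacetic acid, OC(=O)C(F)(F)F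
Why: Proposed new method: each ketone oxygen binds electrophilic divalent palladium, concerted metalation–deprotonation at the adjacent ortho C–H gives a five-membered palladacycle, K2S2O8 oxidises it to tetravalent palladium, and C–O reductive elimination releases an aryl trifluoroacetate, after which the carbonyl turns to the second ortho C–H and the cycle repeats, twice on ring A and twice on ring B. The closest known reaction type is the Pd- or Ru-catalysed ketone-directed ortho C–H hydroxylation of aryl ketones with persulfate or hypervalent iodine oxidants, which is established only for one ortho position of simple ketones. No ring is closed and no stereocentre is formed. Site selectivity is built into 11, whose only four aromatic C–H bonds are the four ortho to the carbonyls, so the selectivity needed is aryl C–H oxidation over attack at the benzylic CH2 bridge, the ketone α-CH2 groups and the oxygenated rings, and chelation-delivered palladation is what should secure it. The high proportion of TFAA should keep every new oxygen as a trifluoroacetate, which prevents the first-formed ortho-hydroxy ketone from sequestering palladium as an O,O-chelate (the usual reason such reactions stop after one hydroxylation) and keeps both rings too electron-poor for quinone formation, the ring A acetate doing the same for the para oxygen. All four sites are flanked by an alkyl group and are therefore hindered, so a high catalyst loading is planned, and the trifluoroacetates are hydrolysed by water on work-up while the acetate stays.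

Step 7
Reactants: 13 2-[(3-butanoyl-2,4-dihydroxy-6-methoxy-5-methylphenyl)methyl]-3,5-dihydroxy-6-methyl-4-pentanoylphenyl acetate
Product: 14 1-[3-[(3-butanoyl-2,4-dihydroxy-6-methoxy-5-methylphenyl)methyl]-2,4,6-trihydroxy-5-methylphenyl]pentan-1-one (target)
Conditions: K2CO3, MeOH (degassed), 0 °C, Ar; then 1 M HCl
Reagents that add atoms: none
Why: Base-mediated transesterification (methanolysis) should cleave the activated aryl acetate, whose leaving group is a para-acyl phenoxide, at low temperature under argon, so that the electron-rich polyphenol is neither air-oxidised nor scrambled at the methylene bridge.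

Compound list
1 | 2-methylphenol (ortho-cresol) | Cc1ccccc1O | starting material
2 | pentanoyl chloride | CCCCC(Cl)=O | starting material
3 | 2-methylphenyl pentanoate | CCCCC(=O)Oc1ccccc1C | intermediate
4 | 1-(4-hydroxy-3-methylphenyl)pentan-1-one | CCCCC(=O)c1ccc(O)c(C)c1 | intermediate
5 | 2-methylanisole (1-methoxy-2-methylbenzene) | COc1ccccc1C | starting material
6 | butanoyl chloride | CCCC(Cl)=O | starting material
7 | 1-(4-methoxy-3-methylphenyl)butan-1-one | CCCC(=O)c1ccc(OC)c(C)c1 | intermediate
8 | formaldehyde (used as paraformaldehyde) | C=O | starting material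
9 | 1-[3-(chloromethyl)-4-methoxy-5-methylphenyl]butan-1-one | CCCC(=O)c1cc(C)c(OC)c(CCl)c1 | intermediate
10 | 1-[3-[(5-butanoyl-2-methoxy-3-methylphenyl)methyl]-4-hydroxy-5-methylphenyl]pentan-1-one | CCCCC(=O)c1cc(C)c(O)c(Cc2cc(C(=O)CCC)cc(C)c2OC)c1 | intermediate
11 | 2-[(5-butanoyl-2-methoxy-3-methylphenyl)methyl]-6-methyl-4-pentanoylphenyl acetate | CCCCC(=O)c1cc(C)c(OC(C)=O)c(Cc2cc(C(=O)CCC)cc(C)c2OC)c1 | intermediate
12 | 2-[[3-butanoyl-6-methoxy-5-methyl-2,4-bis(trifluoroacetoxy)phenyl]methyl]-6-methyl-4-pentanoyl-3,5-bis(trifluoroacetoxy)phenyl acetate | CCCCC(=O)c1c(OC(=O)C(F)(F)F)c(C)c(OC(C)=O)c(Cc2c(OC(=O)C(F)(F)F)c(C(=O)CCC)c(OC(=O)C(F)(F)F)c(C)c2OC)c1OC(=O)C(F)(F)F | intermediate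
13 | 2-[(3-butanoyl-2,4-dihydroxy-6-methoxy-5-methylphenyl)methyl]-3,5-dihydroxy-6-methyl-4-pentanoylphenyl acetate | CCCCC(=O)c1c(O)c(C)c(OC(C)=O)c(Cc2c(O)c(C(=O)CCC)c(O)c(C)c2OC)c1O | intermediate
14 | 1-[3-[(3-butanoyl-2,4-dihydroxy-6-methoxy-5-methylphenyl)methyl]-2,4,6-trihydroxy-5-methylphenyl]pentan-1-one | CCCCC(=O)c1c(O)c(C)c(O)c(Cc2c(O)c(C(=O)CCC)c(O)c(C)c2OC)c1O | target

Total step count: 7. Longest linear sequence: 6 steps (steps 2, 3, 4, 5, 6, 7 from 2-methylanisole).

Steps most likely to fail

1. Step 6. The oxidation may stall after the first oxygenation of a ring through product inhibition, or palladation may be too slow at C–H bonds flanked by an alkyl group. Oxidation may also stray to the benzylic bridge or degrade the oxygenated rings. Partial acetyl/trifluoroacetyl exchange would be harmless, since it only anticipates step 7. Fallback by known chemistry, setting out from 2, 6 and 8 and returning at 14, with the ring oxygens bought instead of made: purchased 2-methylbenzene-1,3,5-triol F1 is C-acylated with 2 (AlCl3, nitrobenzene) to 1-(2,4,6-trihydroxy-3-methylphenyl)pentan-1-one F2, and with 6 to 1-(2,4,6-trihydroxy-3-methylphenyl)butan-1-one F3. F3 is methylated at its non-chelated, most acidic para hydroxyl (Me2SO4, K2CO3, acetone) to 1-(2,6-dihydroxy-4-methoxy-3-methylphenyl)butan-1-one F4. A phenolic Mannich reaction of F4 with 8 and Me2NH at its single free ring carbon gives 1-[3-[(dimethylamino)methyl]-2,6-dihydroxy-4-methoxy-5-methylphenyl]butan-1-one F5. Heating F5 with F2 in dioxane expels dimethylamine to form the ortho-quinone methide, which F2 traps at its single free ring carbon to give 14.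

2. Step 4. The benzylation of the acyl-deactivated phenol may be sluggish, with ether formation at oxygen or decomposition of the benzyl chloride competing. Fallback, setting out from 4 and 9 and returning at 11, makes the bridge by cross-coupling: 4 is brominated at its free position ortho to the hydroxyl (NBS, MeCN) to 1-(3-bromo-4-hydroxy-5-methylphenyl)pentan-1-one F6 and acetylated (Ac2O, pyridine) to 2-bromo-6-methyl-4-pentanoylphenyl acetate F7. 9 is converted with Zn dust and LiCl in THF into [(5-butanoyl-2-methoxy-3-methylphenyl)methyl]zinc chloride F8. Negishi coupling of F8 with F7 (Pd(OAc)2, SPhos, THF, rt) gives 11 directly, so steps 4 and 5 are bypassed.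

3. Step 3. Chloromethylation may attack a position other than C5, run on to diarylmethane by-products, or hydroxymethylate next to the ketone under acid. The volatile bis(chloromethyl) ether formed from formaldehyde and HCl also calls for closed handling. Fallback, setting out from 6 and returning at 10, fixes the regiochemistry by symmetry: purchased 2,6-dimethylanisole F9 is acylated with 6 (AlCl3, CH2Cl2) at its only activated position to 1-(4-methoxy-3,5-dimethylphenyl)butan-1-one F10. Wohl–Ziegler bromination of one of the two equivalent aryl methyl groups (NBS, AIBN, PhCF3, reflux) gives 1-[3-(bromomethyl)-4-methoxy-5-methylphenyl]butan-1-one F11. F11 replaces 9 under the conditions of step 4 and gives 10.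

Further compounds
F1 | step 6 | 2-methylbenzene-1,3,5-triol (purchased) | Cc1c(O)cc(O)cc1O
F2 | step 6 | 1-(2,4,6-trihydroxy-3-methylphenyl)pentan-1-one | CCCCC(=O)c1c(O)cc(O)c(C)c1O
F3 | step 6 | 1-(2,4,6-trihydroxy-3-methylphenyl)butan-1-one | CCCC(=O)c1c(O)cc(O)c(C)c1O
F4 | step 6 | 1-(2,6-dihydroxy-4-methoxy-3-methylphenyl)butan-1-one | CCCC(=O)c1c(O)cc(OC)c(C)c1O
F5 | step 6 | 1-[3-[(dimethylamino)methyl]-2,6-dihydroxy-4-methoxy-5-methylphenyl]butan-1-one | CCCC(=O)c1c(O)c(C)c(OC)c(CN(C)C)c1O
F6 | step 4 | 1-(3-bromo-4-hydroxy-5-methylphenyl)pentan-1-one | CCCCC(=O)c1cc(C)c(O)c(Br)c1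
F7 | step 4 | 2-bromo-6-methyl-4-pentanoylphenyl acetate | CCCCC(=O)c1cc(C)c(OC(C)=O)c(Br)c1
F8 | step 4 | [(5-butanoyl-2-methoxy-3-methylphenyl)methyl]zinc chloride | CCCC(=O)c1cc(C)c(OC)c(C[Zn]Cl)c1
F9 | step 3 | 2,6-dimethylanisole (purchased) | COc1c(C)cccc1C
F10 | step 3 | 1-(4-methoxy-3,5-dimethylphenyl)butan-1-one | CCCC(=O)c1cc(C)c(OC)c(C)c1
F11 | step 3 | 1-[3-(bromomethyl)-4-methoxy-5-methylphenyl]butan-1-one | CCCC(=O)c1cc(C)c(OC)c(CBr)c1
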